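Decide first what to freeze: the catalyst, which the catalysed step hands back, and the dissolved gas, which transfer refills faster than the catalysed step empties it, even at the full charge (0.27 /h against 0.0540 /h).

substrate 0.020 M; gas phase 9.6 mM (held); catalyst 100 µM; time 10 d

    gas phase ⇌ dissolved gas, rate k1*(csat - [dissolved gas]) (k1 = 0.27 /h, csat = 9.6 mM)
    substrate ⇌ dormant form (K2 = 2.2, k2 = 0.021 /h)
    substrate + dissolved gas → uncatalysed product (k3 = 0.076 /M/h)
    substrate + dissolved gas + catalyst → catalyst + target (k4 = 27000 /M²/h)

* how much target there is at 10 d, in percent of the substrate charged
* concentration of dissolved gas in solution at 10 d, in percent of saturation

With the gas at saturation, the catalysed step is pseudo-first-order in substrate, and dormant form returns at its own constant: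

catalysed constant = 0.0259 /h
release constant = 0.00955 /h

Substrate and dormant form are then a linear pair with two rate constants, whose sum is the catalysed, forward and release constants added and whose product is catalysed times release:

fast = 0.0517 /h
slow = 0.00479 /h

The fast constant is ten times the slow one, so by 10 d you are left with the slow mode. I call the slow constant the drain constant, the rate at which [substrate] + [dormant form] empties into products. With the starting amplitude of that mode:

unconverted = 54.9% × exp(−drain × time) = 17.4%
target = 80.3%
[substrate] = 3.22% of the charge, so saturation = 99.4%

My target should run high, since I froze the gas at saturation from the start, whereas none of it is dissolved at the start, and with substrate at the full charge the balance of transfer against the catalysed step stands at 83.3% of saturation.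

The forecast gives 79% (74% to 84%) and 99.3%, its yield “capped by the slow release of substrate from the dormant pool”.

The flask gives 78.4% of target and 99.3% of saturation. Now read the same flask at 2.5 d: it holds 13.3% substrate and 35.3% dormant form, so 48.6% of the charge is unconverted, with target at 50.0%. Carry that forward on the drain constant for the 7.50 d up to the asked time, and you reckon 20.5% unconverted, where the flask at 10 d holds 19.4%.

The numbers of this flask were chosen freely.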